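The seven-membered ring is disconnected at its C8=C9 olefin (benzo[7]annulene numbering). C9, its methyl and C8 are the isopropenyl group of a p-menthadiene, so this ring can be closed last by ring-closing metathesis between that native isopropenyl group on C9a and a vinyl group at the end of a C4a side chain. In one operation the key step closes the cycloheptene and fixes the Z-trisubstituted C8=C9 olefin. Its precursor is a monocyclic triene syn-diol built from (1S,4R)-p-mentha-2,8-dien-1-ol: Ireland–Claisen 1,3-chirality transfer sets C4a cis to C9a and creates quaternary C5, and Brown alkoxyallylboration sets C6/C7. Acylations and C2 allylic oxidation finish.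

Key step: step 9

Remark: the core is numbered as benzo[7]annulene (six-membered ring C1–C4, C4a, C9a; seven-membered ring C4a, C5–C9, C9a); compounds 1, 5 (hydroxyl cis to isopropenyl), 6, 13 and (−)-Ipc2BOMe are assumed to be commercial.

Step 1
Reactants: 1 angelic acid
Product: 2 (Z)-2-methylbut-2-en-1-ol
Conditions: LiAlH4, Et2O, 0 °C → rt
Reagents that add atoms: none
Why: Hydride reduction of the carboxylic acid to the allylic alcohol, which should leave the trisubstituted Z-olefin and its geometry untouched.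

Step 2
Reactants: 2 (Z)-2-methylbut-2-en-1-ol
Product: 3 [(2S,3R)-2,3-dimethyloxiran-2-yl]methanol
Conditions: Ti(OiPr)4 (cat.), L-(+)-DIPT (cat.), t-BuOOH, 4 Å MS, CH2Cl2, −20 °C
Reagents that add atoms: tert-butyl hydroperoxide CC(C)(C)OO
Why: Sharpless asymmetric epoxidation; syn oxygen transfer keeps the cis relation of C3-methyl and CH2OH, and L-(+)-tartrate should deliver oxygen to the face that gives 2S,3R (the same facial sense that converts Z-allylic alcohols such as nerol into 2S,3R epoxides).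

Step 3
Reactants: 3 [(2S,3R)-2,3-dimethyloxiran-2-yl]methanol
Product: 4 (2R,3R)-2,3-dimethyloxirane-2-carboxylic acid
Conditions: TEMPO (cat.), PhI(OAc)2, MeCN/H2O, rt
Reagents that add atoms: water O
Why: TEMPO/iodine(III) oxidation of the primary alcohol through the aldehyde hydrate to the acid, mild enough to spare the epoxide; both stereocenters are untouched (C2 changes from S to R only through CIP priority).

Step 4
Reactants: 5 (1S,4R)-1-methyl-4-(prop-1-en-2-yl)cyclohex-2-en-1-ol; 6 2-methylpropanoic anhydride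
Product: 7 (1S,4R)-1-methyl-4-(prop-1-en-2-yl)cyclohex-2-en-1-yl 2-methylpropanoate
Conditions: Et3N, DMAP, CH2Cl2, rt → 40 °C
Reagents that add atoms: 2-methylpropanoic anhydride CC(C)C(=O)OC(=O)C(C)C
Why: DMAP-catalysed acylation of the tertiary allylic alcohol under basic conditions, which should avoid ionisation of the allylic C–O bond; C1 and C4 are not involved.

Step 5
Reactants: 7 (1S,4R)-1-methyl-4-(prop-1-en-2-yl)cyclohex-2-en-1-yl 2-methylpropanoate
Product: 11 2-methyl-2-[(1S,6R)-3-methyl-6-(prop-1-en-2-yl)cyclohex-2-en-1-yl]propan-1-ol, via lithium ester enolate 8 (not isolated), via silyl ketene acetal 9 (not isolated), via trimethylsilyl ester 10 (not isolated)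
Conditions: LDA, TMSCl, THF, −78 °C → rt; then LiAlH4 (excess), 0 °C
Reagents that add atoms: none
Why: Ireland–Claisen rearrangement: the [3,3] shift of 9 is suprafacial across the cyclohexene, so the C–CMe2 bond should form on the face that carried the ester oxygen, cis to the isopropenyl group, which sets the future C4a (S) and quaternary C5 while the olefin moves to the methyl-bearing position; LiAlH4 then reduces silyl ester 10 in the same flask.

Step 6
Reactants: 11 2-methyl-2-[(1S,6R)-3-methyl-6-(prop-1-en-2-yl)cyclohex-2-en-1-yl]propan-1-ol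
Product: 12 2-methyl-2-[(1S,6R)-3-methyl-6-(prop-1-en-2-yl)cyclohex-2-en-1-yl]propanal
Conditions: Dess–Martin periodinane, NaHCO3, CH2Cl2, 0 °C
Reagents that add atoms: none
Why: Dess–Martin oxidation of the neopentylic primary alcohol; the aldehyde has no α-hydrogen, and buffered cold conditions with immediate use should prevent carbonyl-ene cyclisation onto the isopropenyl group.

Step 7
Reactants: 12 2-methyl-2-[(1S,6R)-3-methyl-6-(prop-1-en-2-yl)cyclohex-2-en-1-yl]propanal; 13 3-(methoxymethoxy)prop-1-ene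
Product: 16 (3R,4R)-4-(methoxymethoxy)-2-methyl-2-[(1S,6R)-3-methyl-6-(prop-1-en-2-yl)cyclohex-2-en-1-yl]hex-5-en-3-ol, via Z-alkoxyallyl-diisopinocampheylborane 14 (not isolated), via borinate ester 15 (not isolated)
Conditions: 13, s-BuLi, THF, −78 °C; (−)-Ipc2BOMe; BF3·OEt2; then 12, −78 °C; NaOH, H2O2, 0 °C → rt
Reagents that add atoms: 3-(methoxymethoxy)prop-1-ene C=CCOCOC
Why: Brown γ-alkoxyallylboration: the closed Zimmerman–Traxler transition state of the Z-γ-alkoxyallylborane gives the syn relation of the two oxygenated carbons, and the isopinocampheyl groups derived from (+)-α-pinene direct attack to the Si face of the aldehyde, which should set 3R (future C6) and hence 4R (future C7).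

Step 8
Reactants: 16 (3R,4R)-4-(methoxymethoxy)-2-methyl-2-[(1S,6R)-3-methyl-6-(prop-1-en-2-yl)cyclohex-2-en-1-yl]hex-5-en-3-ol
Product: 17 (3R,4R)-2-methyl-2-[(1S,6R)-3-methyl-6-(prop-1-en-2-yl)cyclohex-2-en-1-yl]hex-5-ene-3,4-diol
Conditions: Me2BBr, CH2Cl2, −78 °C; then aq. NaHCO3
Reagents that add atoms: none
Why: Bromoborane cleavage of the MOM acetal at low temperature, which avoids protic acid that could add the hydroxyl groups across the olefins; no stereocenter is involved.

Step 9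
Reactants: 17 (3R,4R)-2-methyl-2-[(1S,6R)-3-methyl-6-(prop-1-en-2-yl)cyclohex-2-en-1-yl]hex-5-ene-3,4-diol
Product: 18 (4aS,6R,7R,9aR)-3,5,5,9-tetramethyl-2,4a,5,6,7,9a-hexahydro-1H-benzo[7]annulene-6,7-diol
Conditions: Grubbs II (5 mol%), 1,4-benzoquinone (10 mol%), CH2Cl2 (0.005 M), 40 °C
Reagents that add atoms: none
Why: Ring-closing olefin metathesis by the Chauvin mechanism: the ruthenium alkylidene loads on the monosubstituted vinyl group, adds intramolecularly [2+2] to the 1,1-disubstituted isopropenyl olefin on C9a and cycloreverts to the C8=C9 olefin with loss of ethylene. The closest known reaction type is the metathesis closure of carvone- or limonene-derived isopropenyl dienes to trisubstituted cycloheptenes used for hydroazulene terpenoids. The seven-membered carbocycle is closed by forming the endocyclic C8=C9 double bond (both olefin carbons become ring members), and the ring size forces the Z geometry. No stereocenter is created; C4a, C6, C7 and C9a come unchanged from steps 5 and 7. The step needs cyclisation to win over cross-metathesis oligomerisation and the C3=C4 ring olefin to stay out: the cis disposition of the two side chains on C4a/C9a, the gem-dimethyl group at C5 and high dilution favour closure, and the endocyclic trisubstituted olefin has no productive ring-opening pathway. The free allylic C7 hydroxyl is tolerated, and benzoquinone should suppress Ru–H olefin migration.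

Step 10
Reactants: 18 (4aS,6R,7R,9aR)-3,5,5,9-tetramethyl-2,4a,5,6,7,9a-hexahydro-1H-benzo[7]annulene-6,7-diol; 1 angelic acid
Product: 20 (4aS,6R,7R,9aR)-6-hydroxy-3,5,5,9-tetramethyl-2,4a,5,6,7,9a-hexahydro-1H-benzo[7]annulen-7-yl (Z)-2-methylbut-2-enoate, via angelic 2,4,6-trichlorobenzoic anhydride 19 (not isolated)
Conditions: 1, 2,4,6-Cl3C6H2COCl, Et3N, toluene, rt; then 18, 80 °C
Reagents that add atoms: angelic acid C/C=C(/C)C(=O)O
Why: DMAP-free mixed-anhydride (Yamaguchi-type) acylation, a protocol that transfers the angeloyl group without Z→E isomerisation; the allylic C7–OH should react while the C6–OH next to quaternary C5 is too hindered.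

Step 11
Reactants: 20 (4aS,6R,7R,9aR)-6-hydroxy-3,5,5,9-tetramethyl-2,4a,5,6,7,9a-hexahydro-1H-benzo[7]annulen-7-yl (Z)-2-methylbut-2-enoate; 4 (2R,3R)-2,3-dimethyloxirane-2-carboxylic acid
Product: 22 (4aS,6R,7R,9aR)-3,5,5,9-tetramethyl-7-[(Z)-2-methylbut-2-enoyloxy]-2,4a,5,6,7,9a-hexahydro-1H-benzo[7]annulen-6-yl (2R,3R)-2,3-dimethyloxirane-2-carboxylate, via epoxyangelic 2,4,6-trichlorobenzoic anhydride 21 (not isolated)
Conditions: 4, 2,4,6-Cl3C6H2COCl, Et3N, THF, rt; then 20, DMAP, toluene, 50 °C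
Reagents that add atoms: (2R,3R)-2,3-dimethyloxirane-2-carboxylic acid OC(=O)[C@]1(C)O[C@@H]1C
Why: Yamaguchi esterification; the small tied-back oxiranyl acyl group and DMAP catalysis should allow acylation of the hindered C6–OH, and the acid cannot epimerise (quaternary C2).

Step 12
Reactants: 22 (4aS,6R,7R,9aR)-3,5,5,9-tetramethyl-7-[(Z)-2-methylbut-2-enoyloxy]-2,4a,5,6,7,9a-hexahydro-1H-benzo[7]annulen-6-yl (2R,3R)-2,3-dimethyloxirane-2-carboxylate
Product: 23 (4aS,6R,7R,9aR)-3,5,5,9-tetramethyl-7-[(Z)-2-methylbut-2-enoyloxy]-2-oxo-2,4a,5,6,7,9a-hexahydro-1H-benzo[7]annulen-6-yl (2R,3R)-2,3-dimethyloxirane-2-carboxylate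
Conditions: Rh2(cap)4 (1 mol%), t-BuOOH (70% aq.), DCE, 40 °C
Reagents that add atoms: tert-butyl hydroperoxide CC(C)(C)OO
Why: Dirhodium caprolactamate/TBHP allylic C–H oxidation (peroxyl-radical hydrogen abstraction, mixed peroxide, enone): C2 is the only allylic methylene of the electron-rich C3=C4 olefin, the C7–H is deactivated by its acyloxy group and the other allylic C–H bonds are tertiary or primary; no stereocenter is involved.

Compound list
1 | angelic acid, (Z)-2-methylbut-2-enoic acid | C/C=C(/C)C(=O)O | starting material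
2 | (Z)-2-methylbut-2-en-1-ol | C/C=C(/C)CO | intermediate
3 | [(2S,3R)-2,3-dimethyloxiran-2-yl]methanol | OC[C@]1(C)O[C@@H]1C | intermediate
4 | (2R,3R)-2,3-dimethyloxirane-2-carboxylic acid | OC(=O)[C@]1(C)O[C@@H]1C | intermediate
5 | (1S,4R)-1-methyl-4-(prop-1-en-2-yl)cyclohex-2-en-1-ol, (1S,4R)-p-mentha-2,8-dien-1-ol | C[C@@]1(O)C=C[C@H](C(C)=C)CC1 | starting material
6 | 2-methylpropanoic anhydride | CC(C)C(=O)OC(=O)C(C)C | starting material
7 | (1S,4R)-1-methyl-4-(prop-1-en-2-yl)cyclohex-2-en-1-yl 2-methylpropanoate | CC(C)C(=O)O[C@]1(C)C=C[C@H](C(C)=C)CC1 | intermediate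
8 | lithium enolate of 7 | [Li]OC(=C(C)C)O[C@]1(C)C=C[C@H](C(C)=C)CC1 | intermediate
9 | trimethylsilyl ketene acetal of 7 | C[Si](C)(C)OC(=C(C)C)O[C@]1(C)C=C[C@H](C(C)=C)CC1 | intermediate
10 | trimethylsilyl 2-methyl-2-[(1S,6R)-3-methyl-6-(prop-1-en-2-yl)cyclohex-2-en-1-yl]propanoate | CC1=C[C@@H]([C@@H](CC1)C(C)=C)C(C)(C)C(=O)O[Si](C)(C)C | intermediate
11 | 2-methyl-2-[(1S,6R)-3-methyl-6-(prop-1-en-2-yl)cyclohex-2-en-1-yl]propan-1-ol | CC1=C[C@@H]([C@@H](CC1)C(C)=C)C(C)(C)CO | intermediate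
12 | 2-methyl-2-[(1S,6R)-3-methyl-6-(prop-1-en-2-yl)cyclohex-2-en-1-yl]propanal | CC1=C[C@@H]([C@@H](CC1)C(C)=C)C(C)(C)C=O | intermediate
13 | 3-(methoxymethoxy)prop-1-ene, allyl MOM ether | C=CCOCOC | starting material
14 | [(Z)-3-(methoxymethoxy)prop-2-en-1-yl]diisopinocampheylborane, Ipc from (+)-α-pinene | COCO/C=C\CB([C@@H]1C[C@@H]2C[C@H]([C@H]1C)C2(C)C)[C@@H]1C[C@@H]2C[C@H]([C@H]1C)C2(C)C | intermediate
15 | diisopinocampheylborinate ester of 16 | CC1=C[C@@H]([C@@H](CC1)C(C)=C)C(C)(C)[C@@H](OB([C@@H]2C[C@@H]3C[C@H]([C@H]2C)C3(C)C)[C@@H]2C[C@@H]3C[C@H]([C@H]2C)C3(C)C)[C@H](OCOC)C=C | intermediate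
16 | (3R,4R)-4-(methoxymethoxy)-2-methyl-2-[(1S,6R)-3-methyl-6-(prop-1-en-2-yl)cyclohex-2-en-1-yl]hex-5-en-3-ol | CC1=C[C@@H]([C@@H](CC1)C(C)=C)C(C)(C)[C@@H](O)[C@H](OCOC)C=C | intermediate
17 | (3R,4R)-2-methyl-2-[(1S,6R)-3-methyl-6-(prop-1-en-2-yl)cyclohex-2-en-1-yl]hex-5-ene-3,4-diol | CC1=C[C@@H]([C@@H](CC1)C(C)=C)C(C)(C)[C@@H](O)[C@H](O)C=C | intermediate
18 | (4aS,6R,7R,9aR)-3,5,5,9-tetramethyl-2,4a,5,6,7,9a-hexahydro-1H-benzo[7]annulene-6,7-diol | O[C@@H]1C=C(C)[C@@H]2CCC(C)=C[C@@H]2C(C)(C)[C@H]1O | intermediate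
19 | (Z)-2-methylbut-2-enoic 2,4,6-trichlorobenzoic anhydride | C/C=C(/C)C(=O)OC(=O)c1c(Cl)cc(Cl)cc1Cl | intermediate
20 | (4aS,6R,7R,9aR)-6-hydroxy-3,5,5,9-tetramethyl-2,4a,5,6,7,9a-hexahydro-1H-benzo[7]annulen-7-yl (Z)-2-methylbut-2-enoate | C/C=C(/C)C(=O)O[C@@H]1C=C(C)[C@@H]2CCC(C)=C[C@@H]2C(C)(C)[C@H]1O | intermediate
21 | (2R,3R)-2,3-dimethyloxirane-2-carboxylic 2,4,6-trichlorobenzoic anhydride | Clc1cc(Cl)c(C(=O)OC(=O)[C@]2(C)O[C@@H]2C)c(Cl)c1 | intermediate
22 | (4aS,6R,7R,9aR)-3,5,5,9-tetramethyl-7-[(Z)-2-methylbut-2-enoyloxy]-2,4a,5,6,7,9a-hexahydro-1H-benzo[7]annulen-6-yl (2R,3R)-2,3-dimethyloxirane-2-carboxylate | C/C=C(/C)C(=O)O[C@@H]1C=C(C)[C@@H]2CCC(C)=C[C@@H]2C(C)(C)[C@H]1OC(=O)[C@]1(C)O[C@@H]1C | intermediate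
23 | (4aS,6R,7R,9aR)-3,5,5,9-tetramethyl-7-[(Z)-2-methylbut-2-enoyloxy]-2-oxo-2,4a,5,6,7,9a-hexahydro-1H-benzo[7]annulen-6-yl (2R,3R)-2,3-dimethyloxirane-2-carboxylate | C/C=C(/C)C(=O)O[C@@H]1C=C(C)[C@@H]2CC(=O)C(C)=C[C@@H]2C(C)(C)[C@H]1OC(=O)[C@]1(C)O[C@@H]1C | target

Total step count: 12. Longest linear sequence: 9 steps (steps 4–12, from 5 to 23); steps 1–3 form the side branch to acid 4.

Steps most likely to fail

Step 12: hydrogen abstraction at the competing allylic sites (C9a–H, C4a–H, C7–H) or peroxide capture at C4 may cause over-oxidation and a transposed enone on the fully acylated substrate. The fallback sets out from diol 18 and moves the C–H oxidation ahead of the acylations. Silylation (TESOTf, 2,6-lutidine, CH2Cl2) should give bis(triethylsilyl) ether F1. CrO3·3,5-dimethylpyrazole (CH2Cl2, −20 °C), an electrophilic chromium(VI) oxidant that delivers oxygen to the ring methylene on the methyl-bearing olefin terminus, should give enone F2. HF·pyridine should give enone diol F3, and angeloylation as in step 10 should give monoester F4. Yamaguchi esterification with 4 as in step 11 comes back to the route at 23.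

Step 11: slow acylation of the neopentylic C6–OH may allow DMAP-induced Z→E isomerisation or 1,2-migration of the neighbouring angelate. The fallback sets out from 16, where the hindered hydroxyl is the only free one and no sensitive ester is present. Deprotonation (KHMDS, THF, −78 °C) and acylation with mixed anhydride 21 should give epoxy ester F5. Ring-closing metathesis as in step 9 should give bicyclic MOM ether F6, and MOM cleavage (TESOTf/2,2′-bipyridyl, then H2O) should give allylic alcohol F7. Angeloylation as in step 10 comes back to the route at 22.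

Step 5: ionisation or elimination of the tertiary allylic ketene acetal may compete with the [3,3] shift, which must form a bond next to the cis isopropenyl group. The fallback sets out from 5. Eschenmoser–Claisen rearrangement with 1-methoxy-N,N,2-trimethylprop-1-en-1-amine (xylene, 140 °C; neutral, same suprafacial transfer) should give amide F8. LiEt3BH (THF, rt) should reduce the tertiary amide to the primary alcohol, which comes back to the route at 11.

Further compounds
F1 | step 12 | (4aS,6R,7R,9aR)-3,5,5,9-tetramethyl-6,7-bis(triethylsilyloxy)-2,4a,5,6,7,9a-hexahydro-1H-benzo[7]annulene | CC[Si](CC)(CC)O[C@@H]1C=C(C)[C@@H]2CCC(C)=C[C@@H]2C(C)(C)[C@H]1O[Si](CC)(CC)CC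
F2 | step 12 | (4aS,6R,7R,9aR)-3,5,5,9-tetramethyl-6,7-bis(triethylsilyloxy)-1,4a,5,6,7,9a-hexahydro-2H-benzo[7]annulen-2-one | CC[Si](CC)(CC)O[C@@H]1C=C(C)[C@@H]2CC(=O)C(C)=C[C@@H]2C(C)(C)[C@H]1O[Si](CC)(CC)CC
F3 | step 12 | (4aS,6R,7R,9aR)-6,7-dihydroxy-3,5,5,9-tetramethyl-1,4a,5,6,7,9a-hexahydro-2H-benzo[7]annulen-2-one | O[C@@H]1C=C(C)[C@@H]2CC(=O)C(C)=C[C@@H]2C(C)(C)[C@H]1O
F4 | step 12 | (4aS,6R,7R,9aR)-6-hydroxy-3,5,5,9-tetramethyl-2-oxo-2,4a,5,6,7,9a-hexahydro-1H-benzo[7]annulen-7-yl (Z)-2-methylbut-2-enoate | C/C=C(/C)C(=O)O[C@@H]1C=C(C)[C@@H]2CC(=O)C(C)=C[C@@H]2C(C)(C)[C@H]1O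
F5 | step 11 | (3R,4R)-4-(methoxymethoxy)-2-methyl-2-[(1S,6R)-3-methyl-6-(prop-1-en-2-yl)cyclohex-2-en-1-yl]hex-5-en-3-yl (2R,3R)-2,3-dimethyloxirane-2-carboxylate | CC1=C[C@@H]([C@@H](CC1)C(C)=C)C(C)(C)[C@@H](OC(=O)[C@]2(C)O[C@@H]2C)[C@H](OCOC)C=C
F6 | step 11 | (4aS,6R,7R,9aR)-7-(methoxymethoxy)-3,5,5,9-tetramethyl-2,4a,5,6,7,9a-hexahydro-1H-benzo[7]annulen-6-yl (2R,3R)-2,3-dimethyloxirane-2-carboxylate | COCO[C@@H]1C=C(C)[C@@H]2CCC(C)=C[C@@H]2C(C)(C)[C@H]1OC(=O)[C@]1(C)O[C@@H]1C
F7 | step 11 | (4aS,6R,7R,9aR)-7-hydroxy-3,5,5,9-tetramethyl-2,4a,5,6,7,9a-hexahydro-1H-benzo[7]annulen-6-yl (2R,3R)-2,3-dimethyloxirane-2-carboxylate | O[C@@H]1C=C(C)[C@@H]2CCC(C)=C[C@@H]2C(C)(C)[C@H]1OC(=O)[C@]1(C)O[C@@H]1C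
F8 | step 5 | N,N,2-trimethyl-2-[(1S,6R)-3-methyl-6-(prop-1-en-2-yl)cyclohex-2-en-1-yl]propanamide | CC1=C[C@@H]([C@@H](CC1)C(C)=C)C(C)(C)C(=O)N(C)C
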